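**Retrosynthetic overview**

- Feature: in ring A the carboxyl carbon C1 and the diaryl-ether carbon C6 are neighbours, and C1 lies next to the methoxy carbon C2 (C3 carries the carbinol). An oxygen nucleophile at C6 and a carbon electrophile at C1, beside OMe, is the addition pattern of a 3-methoxybenzyne.
- Key disconnection: C6–O(ring B) and C1–CO2H are cut together, giving silylaryl triflate 16 (aryne precursor), the potassium salt of ring B phenol 22, and CO2 (23).
- 16 comes from 4-bromo-3-methoxyphenol (1): aryllithium addition to isovaleraldehyde, oxidation and CBS reduction to the (S)-carbinol, TIPS protection, carbamate-directed silylation at C1, triflation of the C6 oxygen.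
- 22 comes from creosol (17): ortho-formylation, O-demethylation, selective SEM protection, dioxolane formation.
- No ring is formed anywhere (both benzene rings are bought). Fluoride then removes TIPS and SEM, and mild acid frees the aldehyde.

Key step: step 14

Remark on the chemistry: ring A is numbered C1 (CO2H), C2 (OMe), C3 (carbinol side chain), C6 (aryl ether). The carbinol carbon of the target is (S) (O > aryl > CH2 > H). 4-Bromo-3-methoxyphenol, isovaleraldehyde and creosol are assumed to be purchased.

**Route**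

Step 1
Reactants: 1 4-bromo-3-methoxyphenol
Product: 2 tert-butyl(4-bromo-3-methoxyphenoxy)dimethylsilane
Conditions: TBSCl, imidazole, DMF, rt
Reagents that add atoms: tert-butyldimethylsilyl chloride, CC(C)(C)[Si](C)(C)Cl
Why: Imidazole-assisted O-silylation of the phenol removes the acidic proton before the halogen–metal exchange and gives an aryl silyl ether that tolerates n-BuLi at −78 °C.

Step 2
Reactants: 2 tert-butyl(4-bromo-3-methoxyphenoxy)dimethylsilane, 3 isovaleraldehyde (3-methylbutanal)
Product: 5 rac-1-[4-(tert-butyldimethylsilyloxy)-2-methoxyphenyl]-3-methylbutan-1-ol, via aryllithium 4 (not isolated)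
Conditions: n-BuLi, THF, −78 °C; then 3, −78 °C; aq NH4Cl
Reagents that add atoms: none
Why: Bromine–lithium exchange is faster than attack on the silyl ether at −78 °C and the aryllithium adds 1,2 to the aldehyde, forming the bond between ring A C3 and the carbinol carbon; the carbinol is racemic here and is set in steps 3 and 4.

Step 3
Reactants: 5 rac-1-[4-(tert-butyldimethylsilyloxy)-2-methoxyphenyl]-3-methylbutan-1-ol
Product: 6 1-[4-(tert-butyldimethylsilyloxy)-2-methoxyphenyl]-3-methylbutan-1-one
Conditions: Dess–Martin periodinane, NaHCO3, CH2Cl2, 0 °C to rt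
Reagents that add atoms: none
Why: Dess–Martin oxidation of a secondary benzylic alcohol, buffered with NaHCO3 so that the aryl silyl ether is not cleaved by the acetic acid released.

Step 4
Reactants: 6 1-[4-(tert-butyldimethylsilyloxy)-2-methoxyphenyl]-3-methylbutan-1-one
Product: 7 (S)-1-[4-(tert-butyldimethylsilyloxy)-2-methoxyphenyl]-3-methylbutan-1-ol
Conditions: (R)-2-methyl-CBS-oxazaborolidine (0.2 equiv), BH3·SMe2, THF, −20 °C; MeOH quench
Reagents that add atoms: none
Why: Corey–Bakshi–Shibata reduction, in which the aryl group is the large and the isobutyl group the small ketone substituent, so the (R)-oxazaborolidine–borane complex delivers hydride to the face that gives the (S)-carbinol (the same sense as acetophenone to (S)-1-phenylethanol).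

Step 5
Reactants: 7 (S)-1-[4-(tert-butyldimethylsilyloxy)-2-methoxyphenyl]-3-methylbutan-1-ol
Product: 8 (S)-tert-butyl{3-methoxy-4-[3-methyl-1-(triisopropylsilyloxy)butyl]phenoxy}dimethylsilane
Conditions: TIPSOTf, 2,6-lutidine, CH2Cl2, −78 to 0 °C
Reagents that add atoms: triisopropylsilyl trifluoromethanesulfonate, CC(C)[Si](OS(=O)(=O)C(F)(F)F)(C(C)C)C(C)C
Why: O-silylation with the silyl triflate and a hindered base protects the secondary alcohol with retention at carbon as a TIPS ether, bulky enough to withstand the organolithium, the amine bases and the fluoride of step 14.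

Step 6
Reactants: 8 (S)-tert-butyl{3-methoxy-4-[3-methyl-1-(triisopropylsilyloxy)butyl]phenoxy}dimethylsilane
Product: 9 (S)-3-methoxy-4-[3-methyl-1-(triisopropylsilyloxy)butyl]phenol
Conditions: K2CO3, MeOH, rt
Reagents that add atoms: none
Why: Base-catalysed methanolysis cleaves only the aryl silyl ether, because phenoxide leaves silicon far more readily than a hindered secondary alkoxide, so the TIPS ether stays.

Step 7
Reactants: 9 (S)-3-methoxy-4-[3-methyl-1-(triisopropylsilyloxy)butyl]phenol
Product: 10 (S)-3-methoxy-4-[3-methyl-1-(triisopropylsilyloxy)butyl]phenyl N-isopropylcarbamate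
Conditions: i-PrNCO, Et3N (cat.), CH2Cl2, rt
Reagents that add atoms: isopropyl isocyanate, CC(C)N=C=O
Why: Base-catalysed addition of the phenol to the isocyanate gives the N-isopropyl carbamate, a strong ortho-directing group that can later be removed without acid or fluoride.

Step 8
Reactants: 10 (S)-3-methoxy-4-[3-methyl-1-(triisopropylsilyloxy)butyl]phenyl N-isopropylcarbamate
Product: 14 (S)-3-methoxy-4-[3-methyl-1-(triisopropylsilyloxy)butyl]-2-(trimethylsilyl)phenyl N-isopropylcarbamate, via N-silyl carbamate 11 (not isolated), via ortho-lithiated N-silyl carbamate 12 (not isolated), via N-silyl C-silyl carbamate 13 (not isolated)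
Conditions: TBSOTf, TMEDA, Et2O, 0 °C to rt; n-BuLi, TMEDA, −78 °C; TMSCl, −78 °C to rt; satd aq NaHSO4, 0 °C, brief
Reagents that add atoms: trimethylsilyl chloride, C[Si](C)(C)Cl
Why: Directed ortho-metalation, in which the carbamate (N–H masked in situ by silylation) guides n-BuLi/TMEDA to the adjacent C–H that is also flanked by the methoxy group (ring A C1), the more acidic of its two ortho positions, and TMSCl traps the aryllithium; at −78 °C the benzylic C–H of the TIPS ether on this electron-rich ring should not be deprotonated, so the (S)-centre is kept, and the work-up hydrolyses the N–Si bond.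

Step 9
Reactants: 14 (S)-3-methoxy-4-[3-methyl-1-(triisopropylsilyloxy)butyl]-2-(trimethylsilyl)phenyl N-isopropylcarbamate
Product: 16 (S)-3-methoxy-4-[3-methyl-1-(triisopropylsilyloxy)butyl]-2-(trimethylsilyl)phenyl trifluoromethanesulfonate, via free phenol 15 (not isolated)
Conditions: DBU, Et2NH, MeCN, 40 °C; then PhNTf2, rt
Reagents that add atoms: N-phenylbis(trifluoromethanesulfonimide), O=S(=O)(N(c1ccccc1)S(=O)(=O)C(F)(F)F)C(F)(F)F
Why: E1cB fragmentation of the deprotonated carbamate releases isopropyl isocyanate (scavenged by Et2NH as a urea) and the phenoxide is O-triflated by PhNTf2 in the same flask; neither acid nor fluoride is present, so the aryl–silicon bond and the TIPS ether survive.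

Step 10
Reactants: 17 creosol (2-methoxy-4-methylphenol)
Product: 18 2-hydroxy-3-methoxy-5-methylbenzaldehyde
Conditions: MgCl2, Et3N, paraformaldehyde, MeCN, reflux; 1 M HCl work-up
Reagents that add atoms: formaldehyde (as paraformaldehyde), C=O
Why: Magnesium phenoxide-directed ortho-formylation (Casnati–Skattebøl), in which formaldehyde is delivered to the only free ortho position (the para position carries the methyl group) and the resulting benzylic alkoxide is oxidised by hydride transfer to a second formaldehyde.

Step 11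
Reactants: 18 2-hydroxy-3-methoxy-5-methylbenzaldehyde
Product: 19 2,3-dihydroxy-5-methylbenzaldehyde
Conditions: BBr3, CH2Cl2, −78 to 0 °C; H2O
Reagents that add atoms: none
Why: Lewis acid O-demethylation (bromide attacks the methyl group of the boron-complexed aryl ether) frees the second phenol while the aldehyde is left alone at low temperature.

Step 12
Reactants: 19 2,3-dihydroxy-5-methylbenzaldehyde
Product: 21 2-hydroxy-5-methyl-3-{[2-(trimethylsilyl)ethoxy]methoxy}benzaldehyde, via disodium dianion 20 (not isolated)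
Conditions: NaH (2.2 equiv), DMF, 0 °C; SEMCl (1.0 equiv), 0 °C to rt; aq NH4Cl
Reagents that add atoms: 2-(trimethylsilyl)ethoxymethyl chloride, C[Si](C)(C)CCOCCl
Why: Williamson etherification of the dianion, in which the phenoxide ortho to the formyl group is delocalised into the carbonyl, so one equivalent of SEMCl alkylates the more nucleophilic C3 phenoxide, as is known for mono-alkylation of 2,3-dihydroxybenzaldehyde dianions.

Step 13
Reactants: 21 2-hydroxy-5-methyl-3-{[2-(trimethylsilyl)ethoxy]methoxy}benzaldehyde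
Product: 22 2-(1,3-dioxolan-2-yl)-4-methyl-6-{[2-(trimethylsilyl)ethoxy]methoxy}phenol
Conditions: ethylene glycol, PPTS (cat.), benzene, reflux, Dean–Stark; Et3N quench
Reagents that add atoms: ethylene glycol, OCCO
Why: Acid-catalysed acetalisation with azeotropic removal of water, using an acid weak enough to leave the SEM ether in place; the dioxolane removes the electrophilic carbonyl that would otherwise trap the aryl anion of step 14.

Step 14
Reactants: 16 (S)-3-methoxy-4-[3-methyl-1-(triisopropylsilyloxy)butyl]-2-(trimethylsilyl)phenyl trifluoromethanesulfonate, 22 2-(1,3-dioxolan-2-yl)-4-methyl-6-{[2-(trimethylsilyl)ethoxy]methoxy}phenol, 23 carbon dioxide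
Product: 27 (S)-6-[2-(1,3-dioxolan-2-yl)-4-methyl-6-{[2-(trimethylsilyl)ethoxy]methoxy}phenoxy]-2-methoxy-3-[3-methyl-1-(triisopropylsilyloxy)butyl]benzoic acid, via potassium phenoxide 24 (not isolated), via aryne 25 (not isolated), via aryl anion 26 (not isolated)
Conditions: 22 (1.5 equiv), KH (slight excess), THF, 0 °C; then CO2 (1 atm), KF, 18-crown-6, slow addition of 16 in THF, 0 °C to rt; cold dilute aq HCl to pH 3
Reagents that add atoms: none
Why: Proposed new method: fluoride attacks the C1 silicon of 16 and expels the C6 triflate to give 3-methoxybenzyne 25; phenoxide 24 adds at C6, the aryne carbon remote from the methoxy group, so the charge develops at C1 as aryl anion 26, which is stabilised inductively by its two flanking oxygens and is carboxylated by the CO2 saturating the solution. The closest known reactions are the three-component coupling of arynes, amines and CO2 to anthranilic acids under KF/18-crown-6 in THF and the fluoride-mediated O-arylation of phenols by arynes; the new element is capture of the aryl anion from a phenoxide addition by CO2 in place of a proton. No ring is closed and no stereocentre is formed; the (S)-carbinol, protected as its TIPS ether and remote from the reacting carbons, is not touched. The step needs regioselectivity across the triple bond, which the C2 methoxy group secures by polarising and distorting the aryne (helped by the C3 side chain pressing the methoxy methyl toward C1), and it needs carboxylation to win over protonation, which is secured by making 24 with KH (H2 as the only by-product), by THF in place of a C–H acidic solvent, and by the absence of free phenol. The ring B aldehyde is masked as the dioxolane because a free formyl group would capture 26 intramolecularly to give a xanthenol, and both ortho positions and the para position of 24 are substituted, so C-arylation is excluded.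

Step 15
Reactants: 27 (S)-6-[2-(1,3-dioxolan-2-yl)-4-methyl-6-{[2-(trimethylsilyl)ethoxy]methoxy}phenoxy]-2-methoxy-3-[3-methyl-1-(triisopropylsilyloxy)butyl]benzoic acid
Product: 28 (S)-6-[2-(1,3-dioxolan-2-yl)-6-hydroxy-4-methylphenoxy]-3-(1-hydroxy-3-methylbutyl)-2-methoxybenzoic acid
Conditions: Bu4NF (6 equiv), THF–DMPU, 60 °C; aq NH4Cl, then 1 M HCl to pH 3 at 0 °C
Reagents that add atoms: none
Why: Fluoride-induced desilylation, in which fluoride attacks silicon of the TIPS ether and of the SEM group (the latter fragmenting to ethylene, formaldehyde and the phenoxide), while the dioxolane and the diaryl ether are inert to fluoride and the carbinol carbon is not involved.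

Step 16
Reactants: 28 (S)-6-[2-(1,3-dioxolan-2-yl)-6-hydroxy-4-methylphenoxy]-3-(1-hydroxy-3-methylbutyl)-2-methoxybenzoic acid
Product: 29 tenellic acid B, (S)-6-(2-formyl-6-hydroxy-4-methylphenoxy)-3-(1-hydroxy-3-methylbutyl)-2-methoxybenzoic acid
Conditions: AcOH/THF/H2O (3:1:1), rt
Reagents that add atoms: water, O
Why: Acid-catalysed acetal hydrolysis, fast for an ortho-hydroxyaryl dioxolane, under conditions too mild to ionise the benzylic carbinol, so the (S)-configuration should be retained.

**Compound list**

1 | 4-bromo-3-methoxyphenol | COc1cc(O)ccc1Br | starting material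
2 | tert-butyl(4-bromo-3-methoxyphenoxy)dimethylsilane | COc1cc(O[Si](C)(C)C(C)(C)C)ccc1Br | intermediate
3 | isovaleraldehyde (3-methylbutanal) | CC(C)CC=O | starting material
4 | [4-(tert-butyldimethylsilyloxy)-2-methoxyphenyl]lithium (formed in the flask) | COc1cc(O[Si](C)(C)C(C)(C)C)ccc1[Li] | intermediate
5 | rac-1-[4-(tert-butyldimethylsilyloxy)-2-methoxyphenyl]-3-methylbutan-1-ol | COc1cc(O[Si](C)(C)C(C)(C)C)ccc1C(O)CC(C)C | intermediate
6 | 1-[4-(tert-butyldimethylsilyloxy)-2-methoxyphenyl]-3-methylbutan-1-one | COc1cc(O[Si](C)(C)C(C)(C)C)ccc1C(=O)CC(C)C | intermediate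
7 | (S)-1-[4-(tert-butyldimethylsilyloxy)-2-methoxyphenyl]-3-methylbutan-1-ol | COc1c([C@@H](O)CC(C)C)ccc(O[Si](C)(C)C(C)(C)C)c1 | intermediate
8 | (S)-tert-butyl{3-methoxy-4-[3-methyl-1-(triisopropylsilyloxy)butyl]phenoxy}dimethylsilane | COc1c([C@@H](O[Si](C(C)C)(C(C)C)C(C)C)CC(C)C)ccc(O[Si](C)(C)C(C)(C)C)c1 | intermediate
9 | (S)-3-methoxy-4-[3-methyl-1-(triisopropylsilyloxy)butyl]phenol | COc1c([C@@H](O[Si](C(C)C)(C(C)C)C(C)C)CC(C)C)ccc(O)c1 | intermediate
10 | (S)-3-methoxy-4-[3-methyl-1-(triisopropylsilyloxy)butyl]phenyl N-isopropylcarbamate | COc1c([C@@H](O[Si](C(C)C)(C(C)C)C(C)C)CC(C)C)ccc(OC(=O)NC(C)C)c1 | intermediate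
11 | (S)-3-methoxy-4-[3-methyl-1-(triisopropylsilyloxy)butyl]phenyl N-(tert-butyldimethylsilyl)-N-isopropylcarbamate (formed in the flask) | COc1c([C@@H](O[Si](C(C)C)(C(C)C)C(C)C)CC(C)C)ccc(OC(=O)N(C(C)C)[Si](C)(C)C(C)(C)C)c1 | intermediate
12 | (S)-{2-[N-(tert-butyldimethylsilyl)-N-isopropylcarbamoyloxy]-6-methoxy-5-[3-methyl-1-(triisopropylsilyloxy)butyl]phenyl}lithium (formed in the flask) | COc1c([C@@H](O[Si](C(C)C)(C(C)C)C(C)C)CC(C)C)ccc(OC(=O)N(C(C)C)[Si](C)(C)C(C)(C)C)c1[Li] | intermediate
13 | (S)-3-methoxy-4-[3-methyl-1-(triisopropylsilyloxy)butyl]-2-(trimethylsilyl)phenyl N-(tert-butyldimethylsilyl)-N-isopropylcarbamate (formed in the flask) | COc1c([C@@H](O[Si](C(C)C)(C(C)C)C(C)C)CC(C)C)ccc(OC(=O)N(C(C)C)[Si](C)(C)C(C)(C)C)c1[Si](C)(C)C | intermediate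
14 | (S)-3-methoxy-4-[3-methyl-1-(triisopropylsilyloxy)butyl]-2-(trimethylsilyl)phenyl N-isopropylcarbamate | COc1c([C@@H](O[Si](C(C)C)(C(C)C)C(C)C)CC(C)C)ccc(OC(=O)NC(C)C)c1[Si](C)(C)C | intermediate
15 | (S)-3-methoxy-4-[3-methyl-1-(triisopropylsilyloxy)butyl]-2-(trimethylsilyl)phenol (formed in the flask) | COc1c([C@@H](O[Si](C(C)C)(C(C)C)C(C)C)CC(C)C)ccc(O)c1[Si](C)(C)C | intermediate
16 | (S)-3-methoxy-4-[3-methyl-1-(triisopropylsilyloxy)butyl]-2-(trimethylsilyl)phenyl trifluoromethanesulfonate | COc1c([C@@H](O[Si](C(C)C)(C(C)C)C(C)C)CC(C)C)ccc(OS(=O)(=O)C(F)(F)F)c1[Si](C)(C)C | intermediate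
17 | creosol (2-methoxy-4-methylphenol) | COc1cc(C)ccc1O | starting material
18 | 2-hydroxy-3-methoxy-5-methylbenzaldehyde | COc1cc(C)cc(C=O)c1O | intermediate
19 | 2,3-dihydroxy-5-methylbenzaldehyde | Cc1cc(O)c(O)c(C=O)c1 | intermediate
20 | disodium 3-formyl-5-methylbenzene-1,2-diolate (formed in the flask) | Cc1cc([O-])c([O-])c(C=O)c1.[Na+].[Na+] | intermediate
21 | 2-hydroxy-5-methyl-3-{[2-(trimethylsilyl)ethoxy]methoxy}benzaldehyde | Cc1cc(OCOCC[Si](C)(C)C)c(O)c(C=O)c1 | intermediate
22 | 2-(1,3-dioxolan-2-yl)-4-methyl-6-{[2-(trimethylsilyl)ethoxy]methoxy}phenol | Cc1cc(OCOCC[Si](C)(C)C)c(O)c(C2OCCO2)c1 | intermediate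
23 | carbon dioxide | O=C=O | starting material
24 | potassium 2-(1,3-dioxolan-2-yl)-4-methyl-6-{[2-(trimethylsilyl)ethoxy]methoxy}phenolate (formed in the flask) | Cc1cc(OCOCC[Si](C)(C)C)c([O-])c(C2OCCO2)c1.[K+] | intermediate
25 | (S)-3-methoxy-4-[3-methyl-1-(triisopropylsilyloxy)butyl]-1,2-didehydrobenzene, the aryne with its triple bond between ring A C1 and C6 (formed in the flask) | COC1=C([C@@H](O[Si](C(C)C)(C(C)C)C(C)C)CC(C)C)C=CC#C1 | intermediate
26 | (S)-{6-[2-(1,3-dioxolan-2-yl)-4-methyl-6-{[2-(trimethylsilyl)ethoxy]methoxy}phenoxy]-2-methoxy-3-[3-methyl-1-(triisopropylsilyloxy)butyl]phenyl}potassium (formed in the flask) | COc1c([C@@H](O[Si](C(C)C)(C(C)C)C(C)C)CC(C)C)ccc(Oc2c(OCOCC[Si](C)(C)C)cc(C)cc2C2OCCO2)[c-]1.[K+] | intermediate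
27 | (S)-6-[2-(1,3-dioxolan-2-yl)-4-methyl-6-{[2-(trimethylsilyl)ethoxy]methoxy}phenoxy]-2-methoxy-3-[3-methyl-1-(triisopropylsilyloxy)butyl]benzoic acid | COc1c([C@@H](O[Si](C(C)C)(C(C)C)C(C)C)CC(C)C)ccc(Oc2c(OCOCC[Si](C)(C)C)cc(C)cc2C3OCCO3)c1C(=O)O | intermediate
28 | (S)-6-[2-(1,3-dioxolan-2-yl)-6-hydroxy-4-methylphenoxy]-3-(1-hydroxy-3-methylbutyl)-2-methoxybenzoic acid | COc1c([C@@H](O)CC(C)C)ccc(Oc2c(O)cc(C)cc2C3OCCO3)c1C(=O)O | intermediate
29 | tenellic acid B, (S)-6-(2-formyl-6-hydroxy-4-methylphenoxy)-3-(1-hydroxy-3-methylbutyl)-2-methoxybenzoic acid | COc1c([C@@H](O)CC(C)C)ccc(Oc2c(O)cc(C)cc2C=O)c1C(=O)O | target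

**Step count and risks**

Total step count: 16. Longest linear sequence: 12 steps (steps 1 to 9, then 14 to 16); the ring B branch (steps 10 to 13) joins at step 14.

Steps most likely to fail:

1. Step 14 (the proposed method). The aryl anion may be protonated before CO2 reaches it, for instance by the dioxolane or OCH2O hydrogens within its reach. Alternatively, the phenoxide may be carbonated reversibly by CO2, so that it adds through a carbonate oxygen and then transfers the acyl group to carbon, giving an ester in place of the ether acid. The fallback uses two known reactions and sets out from 16 and 22. Without CO2, CsF in MeCN at rt generates the aryne in the presence of free phenol 22 and the aryl anion is protonated in the flask; this fluoride-mediated O-arylation should give the carboxyl-free diaryl ether (S)-{1-[4-(2-(1,3-dioxolan-2-yl)-4-methyl-6-{[2-(trimethylsilyl)ethoxy]methoxy}phenoxy)-2-methoxyphenyl]-3-methylbutoxy}triisopropylsilane F1. This ether is then lithiated with s-BuLi/TMEDA in THF at −78 °C at ring A C1, the only C–H flanked by two oxygens, and quenched with CO2, which comes back to the route at 27.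

2. Step 8. Lithiation may occur at the other ortho carbon of the carbamate, or at the benzylic C–H, followed by silyl migration from oxygen to carbon and loss of configuration. The fallback sets out from 1 and comes back at 15 (and so at 16). It installs silicon before the stereocentre exists, so that no alkyllithium meets the benzylic silyl ether.
 - 1 with ClC(O)NEt2 and K2CO3 (MeCN, reflux) should give 4-bromo-3-methoxyphenyl N,N-diethylcarbamate F2.
 - LiN(i-Pr)2 with TMSCl already present (THF, −78 °C) deprotonates the C–H between carbamate and methoxy without touching the C–Br bond, giving 4-bromo-3-methoxy-2-(trimethylsilyl)phenyl N,N-diethylcarbamate F3.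
 - Bromine–lithium exchange (n-BuLi, THF, −78 °C) and addition to 3 gives rac-4-(1-hydroxy-3-methylbutyl)-3-methoxy-2-(trimethylsilyl)phenyl N,N-diethylcarbamate F4.
 - Dess–Martin oxidation gives 3-methoxy-4-(3-methylbutanoyl)-2-(trimethylsilyl)phenyl N,N-diethylcarbamate F5.
 - Reduction as in step 4 gives (S)-4-(1-hydroxy-3-methylbutyl)-3-methoxy-2-(trimethylsilyl)phenyl N,N-diethylcarbamate F6.
 - TIPSOTf/2,6-lutidine gives (S)-3-methoxy-4-[3-methyl-1-(triisopropylsilyloxy)butyl]-2-(trimethylsilyl)phenyl N,N-diethylcarbamate F7.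
 - LiAlH4 in THF reduces the carbamate off to phenol 15, which is triflated with PhNTf2/DBU as in the second half of step 9 to give 16.

3. Step 13. The SEM acetal may be lost by acid-catalysed exchange with ethylene glycol, or the dioxolane may revert during isolation, assisted by the free ortho-hydroxyl. The fallback sets out from 21 and comes back at 22. The phenol is first acetylated (Ac2O, pyridine) to 2-formyl-4-methyl-6-{[2-(trimethylsilyl)ethoxy]methoxy}phenyl acetate F8. The now ordinary aryl aldehyde is acetalised under aprotic Noyori conditions (TMSOCH2CH2OTMS, cat. TMSOTf, CH2Cl2, −78 °C) to 2-(1,3-dioxolan-2-yl)-4-methyl-6-{[2-(trimethylsilyl)ethoxy]methoxy}phenyl acetate F9. K2CO3 in MeOH then removes the acetate and gives 22.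

**Further compounds**

F1 | step 14 | (S)-{1-[4-(2-(1,3-dioxolan-2-yl)-4-methyl-6-{[2-(trimethylsilyl)ethoxy]methoxy}phenoxy)-2-methoxyphenyl]-3-methylbutoxy}triisopropylsilane | COc1c([C@@H](O[Si](C(C)C)(C(C)C)C(C)C)CC(C)C)ccc(Oc2c(OCOCC[Si](C)(C)C)cc(C)cc2C2OCCO2)c1
F2 | step 8 | 4-bromo-3-methoxyphenyl N,N-diethylcarbamate | COc1cc(OC(=O)N(CC)CC)ccc1Br
F3 | step 8 | 4-bromo-3-methoxy-2-(trimethylsilyl)phenyl N,N-diethylcarbamate | COc1c(Br)ccc(OC(=O)N(CC)CC)c1[Si](C)(C)C
F4 | step 8 | rac-4-(1-hydroxy-3-methylbutyl)-3-methoxy-2-(trimethylsilyl)phenyl N,N-diethylcarbamate | COc1c(C(O)CC(C)C)ccc(OC(=O)N(CC)CC)c1[Si](C)(C)C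
F5 | step 8 | 3-methoxy-4-(3-methylbutanoyl)-2-(trimethylsilyl)phenyl N,N-diethylcarbamate | COc1c(C(=O)CC(C)C)ccc(OC(=O)N(CC)CC)c1[Si](C)(C)C
F6 | step 8 | (S)-4-(1-hydroxy-3-methylbutyl)-3-methoxy-2-(trimethylsilyl)phenyl N,N-diethylcarbamate | COc1c([C@@H](O)CC(C)C)ccc(OC(=O)N(CC)CC)c1[Si](C)(C)C
F7 | step 8 | (S)-3-methoxy-4-[3-methyl-1-(triisopropylsilyloxy)butyl]-2-(trimethylsilyl)phenyl N,N-diethylcarbamate | COc1c([C@@H](O[Si](C(C)C)(C(C)C)C(C)C)CC(C)C)ccc(OC(=O)N(CC)CC)c1[Si](C)(C)C
F8 | step 13 | 2-formyl-4-methyl-6-{[2-(trimethylsilyl)ethoxy]methoxy}phenyl acetate | CC(=O)Oc1c(C=O)cc(C)cc1OCOCC[Si](C)(C)C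
F9 | step 13 | 2-(1,3-dioxolan-2-yl)-4-methyl-6-{[2-(trimethylsilyl)ethoxy]methoxy}phenyl acetate | CC(=O)Oc1c(C2OCCO2)cc(C)cc1OCOCC[Si](C)(C)C
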